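## Retrosynthetic overview

1. The C5–Cl bond is made last, by electrophilic chlorination of the 5-deschloro azaphilone.
2. Ring B (the pyran, O2–C3 bond) is the only ring that is built. It is closed by 6-endo-dig cycloisomerisation of a ring-open alkynyl vinylogous acid. Ring A is the carbocycle of a resorcylaldehyde, carried through and dearomatised.
3. The C7–O bond, the propanoate and the C7 stereocentre are set together. This is the new step: an enantioselective dearomative propanoyloxylation of the alkynyl resorcylaldehyde with a chiral bis(propanoyloxy)-λ3-iodane.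
4. The C4–C4a (alkyne–aryl) bond comes from a Sonogashira coupling. The partners are 6-bromo-2,4-dihydroxy-3-methylbenzaldehyde (from 5-bromoresorcinol by formylation and C-methylation) and the (3E,5E,7S)-dienyne.
5. The dienyne comes from (S)-2-methylbutan-1-ol (chiral pool, sets C13) by oxidation, Wittig and Horner–Wadsworth–Emmons olefination.

Target as read from the SMILES: a 6H-isochromene-6,8(7H)-dione core numbered C1, O2, C3 to C8a. It carries 5-Cl, 7-Me, 7-O-propanoyl (7R) and a 3-[(1E,3E,5S)-3,5-dimethylhepta-1,3-dienyl] chain whose stereocentre is C13 (S).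

Assumption: the facial sense of the new step (the (R,R)-reagent giving the drawn C7 configuration) is a model-based prediction; if it proves opposite, the (S,S)-reagent from the enantiomeric iodoarene is used in the same way.

## Route

Step 1
Reactants: 1 (S)-2-methylbutan-1-ol
Product: 2 (S)-2-methylbutanal
Conditions: TEMPO (1 mol %), KBr (10 mol %), NaOCl (1.1 equiv, aq., buffered with NaHCO3 to pH 9.5), CH2Cl2/H2O, 0 °C
Reagents that add atoms: none
Why: Anelli oxidation (oxoammonium-mediated) stops at the aldehyde at 0 °C and buffered pH, so the chiral-pool stereocentre (future C13, S) is not enolised.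

Step 2
Reactants: 2 (S)-2-methylbutanal; 3 2-(triphenyl-λ5-phosphanylidene)propanal
Product: 4 (2E,4S)-2,4-dimethylhex-2-enal
Conditions: PhMe, 80 °C, sealed flask, 24 h
Reagents that add atoms: none
Why: Wittig olefination with a stabilised formyl ylide gives the (E)-trisubstituted enal under neutral conditions that leave the now allylic stereocentre intact.

Step 3
Reactants: 5 3-bromo-1-(trimethylsilyl)prop-1-yne; 6 triethyl phosphite
Product: 7 diethyl [3-(trimethylsilyl)prop-2-yn-1-yl]phosphonate
Conditions: neat, 130 °C, EtBr distilled off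
Reagents that add atoms: none
Why: Michaelis–Arbuzov reaction, in which SN2 attack of phosphorus on the propargylic bromide is followed by dealkylation of the phosphonium salt by bromide and driven by loss of volatile bromoethane.

Step 4
Reactants: 7 diethyl [3-(trimethylsilyl)prop-2-yn-1-yl]phosphonate; 4 (2E,4S)-2,4-dimethylhex-2-enal
Product: 9 trimethyl[(3E,5E,7S)-5,7-dimethylnona-3,5-dien-1-yn-1-yl]silane, via lithiated phosphonate 8 (not isolated)
Conditions: LiN(SiMe3)2, THF, −78 °C; then 4, −78 → 0 °C
Reagents that add atoms: none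
Why: Horner–Wadsworth–Emmons olefination with a propargyl-stabilised phosphonate anion adds reversibly and collapses to the (E)-enyne, and 1,2-addition at −78 °C is much faster than γ-deprotonation of 4.

Step 5
Reactants: 9 trimethyl[(3E,5E,7S)-5,7-dimethylnona-3,5-dien-1-yn-1-yl]silane
Product: 10 (3E,5E,7S)-5,7-dimethylnona-3,5-dien-1-yne
Conditions: K2CO3 (0.2 equiv), MeOH, rt; careful concentration (volatile)
Reagents that add atoms: none
Why: Base-catalysed protodesilylation of an alkynylsilane (methoxide attacks silicon, acetylide leaves) changes neither alkene geometry nor the stereocentre.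

Step 6
Reactants: 11 5-bromobenzene-1,3-diol
Product: 13 2-bromo-4,6-dihydroxybenzaldehyde, via aryl iminium salt 12 (not isolated)
Conditions: POCl3 (1.2 equiv), DMF, MeCN, 0 °C → rt; then H2O, 50 °C
Reagents that add atoms: N,N-dimethylformamide CN(C)C=O (formyl carbon); water O (aldehyde oxygen)
Why: Vilsmeier–Haack formylation, in which the chloroiminium ion attacks para to one OH and ortho to the other (the site between the two OH groups is more hindered) and hydrolysis of 12 releases the aldehyde.

Step 7
Reactants: 13 2-bromo-4,6-dihydroxybenzaldehyde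
Product: 14 6-bromo-2,4-dihydroxy-3-methylbenzaldehyde
Conditions: MeI (1.2 equiv), KOH, MeOH/H2O, 65 °C
Reagents that add atoms: iodomethane CI
Why: Classical nuclear C-methylation of a resorcylaldehyde, since in protic medium the hydrogen-bonded ambident phenolate reacts with soft MeI at the carbon between the two oxygens, its most nucleophilic site.

Step 8
Reactants: 14 6-bromo-2,4-dihydroxy-3-methylbenzaldehyde; 10 (3E,5E,7S)-5,7-dimethylnona-3,5-dien-1-yne
Product: 15 6-[(3E,5E,7S)-5,7-dimethylnona-3,5-dien-1-yn-1-yl]-2,4-dihydroxy-3-methylbenzaldehyde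
Conditions: PdCl2(PPh3)2 (5 mol %), CuI (10 mol %), Et3N, DMF (degassed), 60 °C
Reagents that add atoms: none
Why: Sonogashira coupling, in which the ortho formyl group activates the C–Br bond for oxidative addition to zerovalent palladium and no OH sits ortho to the new alkyne, so benzofuran formation is impossible.

Step 9
Reactants: 16 (2R,2'R)-2,2'-[(2-iodo-1,3-phenylene)bis(oxy)]bis[N-(2,4,6-trimethylphenyl)propanamide]
Product: 17 (2R,2'R)-2,2'-{[2-(bis(propanoyloxy)-λ3-iodanyl)-1,3-phenylene]bis(oxy)}bis[N-(2,4,6-trimethylphenyl)propanamide]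
Conditions: NaBO3·4H2O, EtCO2H, 45 °C; H2O, CH2Cl2 extraction, precipitation from CH2Cl2/hexane
Reagents that add atoms: propanoic acid CCC(=O)O
Why: Perborate oxidation of an electron-rich iodoarene in a carboxylic acid is the standard preparation of (diacyloxyiodo)arenes, the solvent acid becomes both ligands on trivalent iodine, and the lactamide stereocentres are untouched.

Step 10
Reactants: 15 6-[(3E,5E,7S)-5,7-dimethylnona-3,5-dien-1-yn-1-yl]-2,4-dihydroxy-3-methylbenzaldehyde; 17 chiral bis(propanoyloxy)-λ3-iodane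
Product: 19 (1R)-4-[(3E,5E,7S)-5,7-dimethylnona-3,5-dien-1-yn-1-yl]-3-formyl-2-hydroxy-1-methyl-6-oxocyclohexa-2,4-dien-1-yl propanoate, via aryloxy-λ3-iodane 18 (not isolated)
Conditions: 17 (1.1 equiv), 4 Å MS, CH2Cl2/PhMe 1:1, −40 °C, dark; short silica plug (returns 16)
Reagents that add atoms: none
Why: Proposed new method: an enantioselective intermolecular Wessely-type dearomative acyloxylation by a preformed chiral diacyloxy-λ3-iodane, used stoichiometrically so that no peracid ever meets the diene; the free 4-OH of 15 (the 2-OH is tied up in a hydrogen bond to the aldehyde) displaces one propanoate on trivalent iodine to give 18, the released propanoic acid stays hydrogen-bonded to a lactamide N–H/C=O arm of the C2-symmetric reagent, and it attacks the most electron-rich ortho carbon (C3 of the arene, methyl-bearing, between the two oxygens, future C7) in an associative SN2′-type displacement of the iodoarene from the face left open by the mesityl amide, so the C–O bond, the ester and the quaternary stereocentre form together, while non-polar solvent and low temperature suppress the free phenoxenium (racemic) path; the closest known reactions are the racemic Wessely oxidation with Pb(OAc)4, racemic ortho-acetoxylation of phenols with PhI(OAc)2, and the intramolecular enantioselective Kita-type dearomative spirolactonisation run with this iodoarene family.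

Step 11
Reactants: 19 ring-open propanoyloxy vinylogous acid
Product: 20 (7S)-3-[(1E,3E,5S)-3,5-dimethylhepta-1,3-dien-1-yl]-7-methyl-6,8-dioxo-7,8-dihydro-6H-isochromen-7-yl propanoate
Conditions: CuI (10 mol %), KH2PO4/K2HPO4 buffer (pH 7.2)/MeCN, rt
Reagents that add atoms: none
Why: 6-endo-dig oxa-cycloisomerisation, in which the hydroxymethylene tautomer adds through oxygen to the distal carbon of the CuI-activated alkyne (also the 1,6-acceptor site of the ynenone) and closes ring B, with C7 untouched (its label changes from R to S only because the ranking of the two ring branches changes).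

Step 12
Reactants: 20 5-deschloro azaphilone propanoate
Product: 21 Sclerketide B, (7R)-5-chloro-3-[(1E,3E,5S)-3,5-dimethylhepta-1,3-dien-1-yl]-7-methyl-6,8-dioxo-7,8-dihydro-6H-isochromen-7-yl propanoate
Conditions: NCS (1.05 equiv), MeCN, 0 °C → rt, dark
Reagents that add atoms: N-chlorosuccinimide O=C1CCC(=O)N1Cl
Why: Electrophilic α-chlorination of a vinylogous ester, since C5 is the terminus of the O2–C3=C4–C4a=C5 dienol ether and the most nucleophilic carbon while the side-chain diene is deactivated by conjugation to the core, and C7 is untouched (its label becomes R because C5–Cl raises the rank of C6).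

## Compound list

1 | (S)-2-methylbutan-1-ol | CC[C@H](C)CO | starting material
2 | (S)-2-methylbutanal | CC[C@H](C)C=O | intermediate
3 | 2-(triphenyl-λ5-phosphanylidene)propanal | CC(C=O)=P(c1ccccc1)(c1ccccc1)c1ccccc1 | starting material
4 | (2E,4S)-2,4-dimethylhex-2-enal | CC[C@H](C)/C=C(\C)C=O | intermediate
5 | 3-bromo-1-(trimethylsilyl)prop-1-yne | C[Si](C)(C)C#CCBr | starting material
6 | triethyl phosphite | CCOP(OCC)OCC | starting material
7 | diethyl [3-(trimethylsilyl)prop-2-yn-1-yl]phosphonate | CCOP(=O)(CC#C[Si](C)(C)C)OCC | intermediate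
8 | lithiated phosphonate (lithium salt of the α-carbanion of 7) | [Li+].CCOP(=O)([CH-]C#C[Si](C)(C)C)OCC | intermediate
9 | trimethyl[(3E,5E,7S)-5,7-dimethylnona-3,5-dien-1-yn-1-yl]silane | CC[C@H](C)/C=C(C)/C=C/C#C[Si](C)(C)C | intermediate
10 | (3E,5E,7S)-5,7-dimethylnona-3,5-dien-1-yne | CC[C@H](C)/C=C(C)/C=C/C#C | intermediate
11 | 5-bromobenzene-1,3-diol (5-bromoresorcinol) | Oc1cc(O)cc(Br)c1 | starting material
12 | (2-bromo-4,6-dihydroxybenzylidene)dimethyliminium dichlorophosphate | C[N+](C)=Cc1c(O)cc(O)cc1Br.[O-]P(=O)(Cl)Cl | intermediate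
13 | 2-bromo-4,6-dihydroxybenzaldehyde | O=Cc1c(O)cc(O)cc1Br | intermediate
14 | 6-bromo-2,4-dihydroxy-3-methylbenzaldehyde | Cc1c(O)cc(Br)c(C=O)c1O | intermediate
15 | 6-[(3E,5E,7S)-5,7-dimethylnona-3,5-dien-1-yn-1-yl]-2,4-dihydroxy-3-methylbenzaldehyde | CC[C@H](C)/C=C(C)/C=C/C#Cc1cc(O)c(C)c(O)c1C=O | intermediate
16 | (2R,2'R)-2,2'-[(2-iodo-1,3-phenylene)bis(oxy)]bis[N-(2,4,6-trimethylphenyl)propanamide] | Ic1c(O[C@H](C)C(=O)Nc2c(C)cc(C)cc2C)cccc1O[C@H](C)C(=O)Nc1c(C)cc(C)cc1C | starting material
17 | (2R,2'R)-2,2'-{[2-(bis(propanoyloxy)-λ3-iodanyl)-1,3-phenylene]bis(oxy)}bis[N-(2,4,6-trimethylphenyl)propanamide] | CCC(=O)OI(OC(=O)CC)c1c(O[C@H](C)C(=O)Nc2c(C)cc(C)cc2C)cccc1O[C@H](C)C(=O)Nc1c(C)cc(C)cc1C | intermediate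
18 | aryloxy(propanoyloxy)-λ3-iodane: iodine carries the chiral aryl group of 17, one propanoate and the C4 oxygen of 15 | CCC(=O)OI(Oc1cc(C#C/C=C/C(C)=C/[C@@H](C)CC)c(C=O)c(O)c1C)c1c(O[C@H](C)C(=O)Nc2c(C)cc(C)cc2C)cccc1O[C@H](C)C(=O)Nc1c(C)cc(C)cc1C | intermediate
19 | (1R)-4-[(3E,5E,7S)-5,7-dimethylnona-3,5-dien-1-yn-1-yl]-3-formyl-2-hydroxy-1-methyl-6-oxocyclohexa-2,4-dien-1-yl propanoate | CCC(=O)O[C@]1(C)C(O)=C(C=O)C(C#C/C=C/C(C)=C/[C@@H](C)CC)=CC1=O | intermediate
20 | (7S)-3-[(1E,3E,5S)-3,5-dimethylhepta-1,3-dien-1-yl]-7-methyl-6,8-dioxo-7,8-dihydro-6H-isochromen-7-yl propanoate | CCC(=O)O[C@]1(C)C(=O)C2=COC(/C=C/C(C)=C/[C@@H](C)CC)=CC2=CC1=O | intermediate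
21 | Sclerketide B, (7R)-5-chloro-3-[(1E,3E,5S)-3,5-dimethylhepta-1,3-dien-1-yl]-7-methyl-6,8-dioxo-7,8-dihydro-6H-isochromen-7-yl propanoate | CCC(=O)O[C@]1(C)C(=O)C2=COC(/C=C/C(C)=C/[C@@H](C)CC)=CC2=C(Cl)C1=O | target

## Step count and risks

Total step count: 12.
Longest linear sequence: 8 steps (1, 2, 4, 5, 8, 10, 11, 12).

**Step 10, the proposed new step.**
- The risks are low facial selectivity if a free phenoxenium ion forms, attack at the C5–H ortho position, and hydroxylation by adventitious water.
- Any C7 epimer is a diastereomer because of C13, so it can be removed at 20.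
- The fallback uses known chemistry, sets out from 15 and comes back at 20.
- 15 undergoes the established copper-mediated enantioselective hydroxylative dearomatisation. The conditions are [Cu(MeCN)4]PF6, the (+)-sparteine surrogate (1R,2S,9S)-11-methyl-7,11-diazatricyclo[7.3.1.0(2,7)]tridecane, i-Pr2NEt, DMAP and O2 in CH2Cl2 at −78 to −10 °C.
- This gives the ring-open tertiary alcohol (3R)-6-[(3E,5E,7S)-5,7-dimethylnona-3,5-dien-1-yn-1-yl]-2,3-dihydroxy-3-methyl-4-oxocyclohexa-1,5-diene-1-carbaldehyde F1.
- Cycloisomerisation with catalytic CuI in pH 7.2 phosphate buffer/MeCN gives (7S)-3-[(1E,3E,5S)-3,5-dimethylhepta-1,3-dien-1-yl]-7-hydroxy-7-methyl-6H-isochromene-6,8(7H)-dione F2.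
- Acylation of the tertiary alcohol with propanoic anhydride and DMAP in CH2Cl2 then gives 20.

**Step 7, the C-methylation.**
- The risks are O-methylation, double alkylation and a modest yield.
- The fallback sets out from 13 and comes back at 14. It installs the methyl group by site-selective halogenation and cross-coupling instead of phenolate alkylation.
- Iodination under phenolate conditions (I2, NaHCO3, H2O/THF, 0 °C) goes between the two oxygens and gives 6-bromo-2,4-dihydroxy-3-iodobenzaldehyde F3.
- Protection with MOMCl and i-Pr2NEt gives 6-bromo-3-iodo-2,4-bis(methoxymethoxy)benzaldehyde F4.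
- A Negishi coupling chemoselective for C–I over C–Br (MeZnCl, PdCl2(dppf) cat., THF, rt) gives 6-bromo-2,4-bis(methoxymethoxy)-3-methylbenzaldehyde F5.
- HCl in MeOH at 45 °C removes both acetals and returns 14.

**Step 12, the late chlorination.**
- The risks are competing attack on the trisubstituted alkene of the side chain and over-chlorination of the pyran.
- The fallback sets out from 14 and comes back at 21. It puts the chlorine on the arene before any alkene is present.
- SO2Cl2 in Et2O at 0 °C chlorinates the only free ring position and gives 6-bromo-5-chloro-2,4-dihydroxy-3-methylbenzaldehyde F6.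
- Sonogashira coupling with 10, selective for C–Br over C–Cl, gives 5-chloro-6-[(3E,5E,7S)-5,7-dimethylnona-3,5-dien-1-yn-1-yl]-2,4-dihydroxy-3-methylbenzaldehyde F7.
- Treatment with 17 as in step 10 passes through the chlorinated aryloxy(propanoyloxy)-λ3-iodane F8. It gives (1R)-5-chloro-4-[(3E,5E,7S)-5,7-dimethylnona-3,5-dien-1-yn-1-yl]-3-formyl-2-hydroxy-1-methyl-6-oxocyclohexa-2,4-dien-1-yl propanoate F9.
- Catalytic CuI in buffered MeCN, as in step 11, closes ring B and gives 21 directly.

## Further compounds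

F1 | step 10 | (3R)-6-[(3E,5E,7S)-5,7-dimethylnona-3,5-dien-1-yn-1-yl]-2,3-dihydroxy-3-methyl-4-oxocyclohexa-1,5-diene-1-carbaldehyde | O[C@]1(C)C(O)=C(C=O)C(C#C/C=C/C(C)=C/[C@@H](C)CC)=CC1=O
F2 | step 10 | (7S)-3-[(1E,3E,5S)-3,5-dimethylhepta-1,3-dien-1-yl]-7-hydroxy-7-methyl-6H-isochromene-6,8(7H)-dione | O[C@]1(C)C(=O)C2=COC(/C=C/C(C)=C/[C@@H](C)CC)=CC2=CC1=O
F3 | step 7 | 6-bromo-2,4-dihydroxy-3-iodobenzaldehyde | O=Cc1c(Br)cc(O)c(I)c1O
F4 | step 7 | 6-bromo-3-iodo-2,4-bis(methoxymethoxy)benzaldehyde | COCOc1cc(Br)c(C=O)c(OCOC)c1I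
F5 | step 7 | 6-bromo-2,4-bis(methoxymethoxy)-3-methylbenzaldehyde | COCOc1cc(Br)c(C=O)c(OCOC)c1C
F6 | step 12 | 6-bromo-5-chloro-2,4-dihydroxy-3-methylbenzaldehyde | Cc1c(O)c(Cl)c(Br)c(C=O)c1O
F7 | step 12 | 5-chloro-6-[(3E,5E,7S)-5,7-dimethylnona-3,5-dien-1-yn-1-yl]-2,4-dihydroxy-3-methylbenzaldehyde | CC[C@H](C)/C=C(C)/C=C/C#Cc1c(Cl)c(O)c(C)c(O)c1C=O
F8 | step 12 | chlorinated aryloxy(propanoyloxy)-λ3-iodane (iodine carries the chiral aryl group of 17, one propanoate and the C4 oxygen of F7) | CCC(=O)OI(Oc1c(Cl)c(C#C/C=C/C(C)=C/[C@@H](C)CC)c(C=O)c(O)c1C)c1c(O[C@H](C)C(=O)Nc2c(C)cc(C)cc2C)cccc1O[C@H](C)C(=O)Nc1c(C)cc(C)cc1C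
F9 | step 12 | (1R)-5-chloro-4-[(3E,5E,7S)-5,7-dimethylnona-3,5-dien-1-yn-1-yl]-3-formyl-2-hydroxy-1-methyl-6-oxocyclohexa-2,4-dien-1-yl propanoate | CCC(=O)O[C@]1(C)C(O)=C(C=O)C(C#C/C=C/C(C)=C/[C@@H](C)CC)=C(Cl)C1=O
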